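The route disconnects the furanone ring at the bond between the lactone carbonyl carbon C1 and the arene carbon C7a (isobenzofuranone numbering). It exploits the ortho relationship of C7a and C3a: the oxygen O2 on the benzylic carbon C3 carries C1 as a tert-butyl carbonate, so that C7a, C3a, C3, O2 and C1 form a five-atom chain. Bromine–lithium exchange at C7a then closes the ring by acyl transfer (Parham cyclization), and acid frees the C4/C5 catechol in the same operation. The precursor is a tris-Boc 6-bromobenzyl alcohol, in which Boc2O supplies C1 and protects both phenols. The more acidic C5 hydroxyl, para to the lactone carbonyl, is finally alkylated with an 11-hydroxyfarnesyl bromide.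

Key step: step 5

Remark: the target has no stereocentre; its two E double bonds are carried in unchanged from (2E,6E)-farnesyl acetate, and compounds 1 and 9 are taken to be commercially available.

Step 1
Reactants: 1 5-bromo-1,2,3-trimethoxybenzene
Product: 2 6-bromo-2,3,4-trimethoxybenzaldehyde
Conditions: Cl2CHOMe, TiCl4, CH2Cl2, 0 °C to rt; aqueous HCl work-up
Reagents that add atoms: dichloromethyl methyl ether COC(Cl)Cl (formyl carbon); water O (formyl oxygen, on hydrolysis)
Why: Rieche formylation, in which the TiCl4-activated ether attacks one of the two equivalent free positions of 1 (each ortho to one methoxy group and para to another), so that only one regioisomer can form and the bromine ends up ortho to the formyl group.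

Step 2
Reactants: 2 6-bromo-2,3,4-trimethoxybenzaldehyde
Product: 3 6-bromo-2,3-dihydroxy-4-methoxybenzaldehyde
Conditions: BCl3 (3 equiv), CH2Cl2, 0 °C to rt; then H2O
Reagents that add atoms: none
Why: Chelation-controlled ether cleavage, in which BCl3 bound to the formyl oxygen removes the ortho methyl group and the resulting aryloxyboron chloride removes the neighbouring one through a five-membered catechol borate, while the remote methoxy group should survive, as in the analogous bis-demethylation of 2,3,4-trimethoxybenzaldehyde.

Step 3
Reactants: 3 6-bromo-2,3-dihydroxy-4-methoxybenzaldehyde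
Product: 4 4-bromo-3-(hydroxymethyl)-6-methoxybenzene-1,2-diol
Conditions: NaBH4, THF/MeOH, 0 °C, Ar; pH 6 buffer work-up, used crude
Reagents that add atoms: none
Why: Borohydride reduction of the aldehyde to the benzylic alcohol, with low temperature and a buffered work-up to keep the electron-rich salicyl alcohol from ionising to a quinone methide.

Step 4
Reactants: 4 4-bromo-3-(hydroxymethyl)-6-methoxybenzene-1,2-diol
Product: 5 tert-butyl 6-bromo-2,3-bis[(tert-butoxycarbonyl)oxy]-4-methoxybenzyl carbonate
Conditions: Boc2O (4 equiv), 4-(dimethylamino)pyridine (0.2 equiv), i-Pr2NEt, CH2Cl2, 0 °C to rt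
Reagents that add atoms: di-tert-butyl dicarbonate CC(C)(C)OC(=O)OC(=O)OC(C)(C)C
Why: Amine-catalysed O-tert-butoxycarbonylation should cap the two phenols first and then the primary alcohol, giving the aryl carbonates as protecting groups and the benzylic carbonate as the tethered source of C1.

Step 5
Reactants: 5 tert-butyl 6-bromo-2,3-bis[(tert-butoxycarbonyl)oxy]-4-methoxybenzyl carbonate
Product: 8 4,5-dihydroxy-6-methoxyisobenzofuran-1(3H)-one, via aryllithium 6 (not isolated), via bis-Boc phthalide 7 (not isolated)
Conditions: t-BuLi (2.05 equiv), THF, −100 °C to −78 °C, high dilution; TFA (1.1 equiv) quench, concentrate; then TFA/CH2Cl2 (1:3), 0 °C to rt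
Reagents that add atoms: none
Why: Bromine–lithium exchange at C7a, which at −100 °C should outrun addition of tert-butyllithium to the hindered carbonates, gives aryllithium 6; its carbanion attacks the carbonyl carbon of the benzylic tert-butyl carbonate held on O2, the tetrahedral intermediate expels lithium tert-butoxide to give lactone 7, and TFA then cleaves the two aryl carbonates to catechol 8. The closest known reaction type is the Parham cyclization of ortho-halobenzyl carbamates to phthalides, together with the anionic Fries-type O-to-C transfer of Boc groups. The furanone ring closes in the 5-exo-trig mode by formation of the C7a–C1 bond. No stereocentre is formed. The step needs chemoselectivity among three carbonates: only the benzylic one lies within reach of C7a through a five-membered transition state, whereas the carbonates on O4 and O5 sit meta and para to the lithiated carbon and can be attacked only intermolecularly, which dilution and low temperature suppress. Should the tetrahedral intermediate open the other way, to the tert-butyl ester with a free benzylic alkoxide, the same lactone should form during the TFA treatment.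

Step 6
Reactants: 9 (2E,6E)-farnesyl acetate
Product: 10 (2E,6E)-10-bromo-11-hydroxy-3,7,11-trimethyldodeca-2,6-dien-1-yl acetate (racemic)
Conditions: N-bromosuccinimide (1.1 equiv), THF/H2O (2:1), 0 °C
Reagents that add atoms: N-bromosuccinimide O=C1CCC(=O)N1Br (bromine); water O (hydroxyl)
Why: Terminal-selective bromohydrin formation of a polyprenyl acetate in aqueous THF (van Tamelen conditions), in which the bromonium ion forms at the most exposed 10,11-alkene and water opens it at the tertiary carbon; the new C10 stereocentre is racemic and is removed in step 7.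

Step 7
Reactants: 10 (2E,6E)-10-bromo-11-hydroxy-3,7,11-trimethyldodeca-2,6-dien-1-yl acetate
Product: 12 (2E,6E)-3,7,11-trimethyldodeca-2,6-diene-1,11-diol, via 10,11-epoxyfarnesol 11 (not isolated)
Conditions: LiAlH4 (3 equiv), THF, 0 °C to reflux; Fieser work-up
Reagents that add atoms: none
Why: LiAlH4 reduction of a bromohydrin, in which the alkoxide closes to the 10,11-epoxide 11, hydride opens it at the less hindered secondary carbon to leave the tertiary alcohol, and the acetate is reduced off in the same pot.

Step 8
Reactants: 12 (2E,6E)-3,7,11-trimethyldodeca-2,6-diene-1,11-diol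
Product: 14 (6E,10E)-12-bromo-2,6,10-trimethyldodeca-6,10-dien-2-ol, via allylic mesylate 13 (not isolated)
Conditions: MsCl (1.05 equiv), Et3N, THF, −45 °C; then LiBr (4 equiv), THF, 0 °C
Reagents that add atoms: lithium bromide [Li+].[Br-] (bromine of 14); methanesulfonyl chloride CS(=O)(=O)Cl (sulfonyl group of the non-isolated 13 only)
Why: Selective mesylation of the primary allylic hydroxyl (the tertiary one is too hindered at −45 °C) followed by SN2 displacement with bromide, a standard route to allylic bromides that keeps the E geometry.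

Step 9
Reactants: 8 4,5-dihydroxy-6-methoxyisobenzofuran-1(3H)-one; 14 (6E,10E)-12-bromo-2,6,10-trimethyldodeca-6,10-dien-2-ol
Product: 15 Farnesylemefuranone E
Conditions: KHCO3 (1.1 equiv), 14 (1.0 equiv), DMF, rt, Ar
Reagents that add atoms: none
Why: Williamson etherification under weak-base control, in which bicarbonate deprotonates only the more acidic C5 hydroxyl (para to the lactone carbonyl, like the 4-hydroxyl of gallates) and its phenoxide displaces the primary allylic bromide by SN2, leaving the C4 hydroxyl and the tertiary alcohol untouched.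

Compound list
1 | 5-bromo-1,2,3-trimethoxybenzene | COc1cc(Br)cc(OC)c1OC | starting material
2 | 6-bromo-2,3,4-trimethoxybenzaldehyde | COc1cc(Br)c(C=O)c(OC)c1OC | intermediate
3 | 6-bromo-2,3-dihydroxy-4-methoxybenzaldehyde | COc1cc(Br)c(C=O)c(O)c1O | intermediate
4 | 4-bromo-3-(hydroxymethyl)-6-methoxybenzene-1,2-diol | COc1cc(Br)c(CO)c(O)c1O | intermediate
5 | tert-butyl 6-bromo-2,3-bis[(tert-butoxycarbonyl)oxy]-4-methoxybenzyl carbonate | COc1cc(Br)c(COC(=O)OC(C)(C)C)c(OC(=O)OC(C)(C)C)c1OC(=O)OC(C)(C)C | intermediate
6 | aryllithium formed from 5 by bromine–lithium exchange (not isolated) | COc1cc([Li])c(COC(=O)OC(C)(C)C)c(OC(=O)OC(C)(C)C)c1OC(=O)OC(C)(C)C | intermediate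
7 | 4,5-bis[(tert-butoxycarbonyl)oxy]-6-methoxyisobenzofuran-1(3H)-one (bis-Boc phthalide, not isolated) | COc1cc2c(c(OC(=O)OC(C)(C)C)c1OC(=O)OC(C)(C)C)COC2=O | intermediate
8 | 4,5-dihydroxy-6-methoxyisobenzofuran-1(3H)-one | COc1cc2c(c(O)c1O)COC2=O | intermediate
9 | (2E,6E)-farnesyl acetate, (2E,6E)-3,7,11-trimethyldodeca-2,6,10-trien-1-yl acetate | CC(=O)OC/C=C(\C)CC/C=C(\C)CCC=C(C)C | starting material
10 | (2E,6E)-10-bromo-11-hydroxy-3,7,11-trimethyldodeca-2,6-dien-1-yl acetate (racemic at C10) | CC(=O)OC/C=C(\C)CC/C=C(\C)CCC(Br)C(C)(C)O | intermediate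
11 | 10,11-epoxyfarnesol, (2E,6E)-9-(3,3-dimethyloxiran-2-yl)-3,7-dimethylnona-2,6-dien-1-ol (racemic, present as its aluminate, not isolated) | OC/C=C(\C)CC/C=C(\C)CCC1OC1(C)C | intermediate
12 | (2E,6E)-3,7,11-trimethyldodeca-2,6-diene-1,11-diol | OC/C=C(\C)CC/C=C(\C)CCCC(C)(C)O | intermediate
13 | (2E,6E)-11-hydroxy-3,7,11-trimethyldodeca-2,6-dien-1-yl methanesulfonate (allylic mesylate, not isolated) | CS(=O)(=O)OC/C=C(\C)CC/C=C(\C)CCCC(C)(C)O | intermediate
14 | (6E,10E)-12-bromo-2,6,10-trimethyldodeca-6,10-dien-2-ol | BrC/C=C(\C)CC/C=C(\C)CCCC(C)(C)O | intermediate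
15 | Farnesylemefuranone E, 4-hydroxy-5-{[(2E,6E)-11-hydroxy-3,7,11-trimethyldodeca-2,6-dien-1-yl]oxy}-6-methoxyisobenzofuran-1(3H)-one | COc1cc2c(c(O)c1OC/C=C(\C)CC/C=C(\C)CCCC(C)(C)O)COC2=O | target

Total step count: 9 steps.
Longest linear sequence: 6 steps (steps 1, 2, 3, 4, 5 and 9); the side chain takes 3 steps (6, 7, 8).

Steps most likely to fail

1. Step 5 (key step). What may go wrong: tert-butyllithium or aryllithium 6 adds to the aryl carbonates, or 6 is protonated before the ring closes, so that exchange and acyl transfer do not run cleanly. Fallback, setting out from 3 and coming back at 8: C1 is brought in as carbon monoxide instead of as a tethered carbonate. Compound 3 would be benzylated (BnBr, K2CO3, DMF) to 2,3-bis(benzyloxy)-6-bromo-4-methoxybenzaldehyde F1 and reduced (NaBH4, MeOH, 0 °C) to [2,3-bis(benzyloxy)-6-bromo-4-methoxyphenyl]methanol F2. Carbonylative lactonization (Pd(OAc)2, 1,3-bis(diphenylphosphino)propane, CO 1 atm, K2CO3, DMF, 90 °C) proceeds by oxidative addition of the aryl bromide to zerovalent palladium formed in situ, CO insertion and capture by the benzylic hydroxyl. It should give 4,5-bis(benzyloxy)-6-methoxyisobenzofuran-1(3H)-one F3. Hydrogenolysis (H2, palladium on carbon (Pd/C), EtOAc) would then return to 8.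

2. Step 4. What may go wrong: the electron-rich salicyl alcohol 4 ionises to an ortho-quinone methide, or a partly acylated intermediate closes to a cyclic carbonate, before all three hydroxyls are capped. Fallback, setting out from 3 and coming back at 8: the phenols are protected as acetals at the aldehyde stage, so the free triol is never handled, and the carbonyl is tethered as a carbamate. Compound 3 would be converted (MOMCl, i-Pr2NEt, CH2Cl2) into 6-bromo-4-methoxy-2,3-bis(methoxymethoxy)benzaldehyde F4 and reduced (NaBH4, MeOH) to [6-bromo-4-methoxy-2,3-bis(methoxymethoxy)phenyl]methanol F5. Acylation (NaH, Et2NCOCl, THF) should give 6-bromo-4-methoxy-2,3-bis(methoxymethoxy)benzyl N,N-diethylcarbamate F6. Parham cyclization (t-BuLi, THF, −78 °C) should then give 6-methoxy-4,5-bis(methoxymethoxy)isobenzofuran-1(3H)-one F7, and HCl in MeOH at 40 °C would remove the acetals to reach 8.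

3. Step 9. What may go wrong: poor site selectivity between the C4 and C5 hydroxyls, and double alkylation. Fallback, setting out from 7 and coming back at 15: the site is fixed by a protecting group instead of by acidity. Lactone 7 would be isolated by replacing the TFA treatment of step 5 with an aqueous NH4Cl quench. Pyrrolidine (1.05 equiv, CH2Cl2, 0 °C) should remove the more electrophilic C5 carbonate, whose aryloxide is stabilised by the para lactone carbonyl; any Boc migration between the neighbouring oxygens also ends with the phenoxide on the more acidic O5. This should give tert-butyl (5-hydroxy-6-methoxy-1-oxo-1,3-dihydroisobenzofuran-4-yl) carbonate F8. Alkylation with 14 (K2CO3, DMF, rt) should give tert-butyl (5-{[(2E,6E)-11-hydroxy-3,7,11-trimethyldodeca-2,6-dien-1-yl]oxy}-6-methoxy-1-oxo-1,3-dihydroisobenzofuran-4-yl) carbonate F9. Methanolysis of the aryl carbonate (K2CO3, MeOH, rt), which spares the allyl ether and the tertiary alcohol, would give 15.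

Further compounds
F1 | step 5 | 2,3-bis(benzyloxy)-6-bromo-4-methoxybenzaldehyde | COc1cc(Br)c(C=O)c(OCc2ccccc2)c1OCc1ccccc1
F2 | step 5 | [2,3-bis(benzyloxy)-6-bromo-4-methoxyphenyl]methanol | COc1cc(Br)c(CO)c(OCc2ccccc2)c1OCc1ccccc1
F3 | step 5 | 4,5-bis(benzyloxy)-6-methoxyisobenzofuran-1(3H)-one | COc1cc2c(c(OCc3ccccc3)c1OCc1ccccc1)COC2=O
F4 | step 4 | 6-bromo-4-methoxy-2,3-bis(methoxymethoxy)benzaldehyde | COc1cc(Br)c(C=O)c(OCOC)c1OCOC
F5 | step 4 | [6-bromo-4-methoxy-2,3-bis(methoxymethoxy)phenyl]methanol | COc1cc(Br)c(CO)c(OCOC)c1OCOC
F6 | step 4 | 6-bromo-4-methoxy-2,3-bis(methoxymethoxy)benzyl N,N-diethylcarbamate | CCN(CC)C(=O)OCc1c(Br)cc(OC)c(OCOC)c1OCOC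
F7 | step 4 | 6-methoxy-4,5-bis(methoxymethoxy)isobenzofuran-1(3H)-one | COc1cc2c(c(OCOC)c1OCOC)COC2=O
F8 | step 9 | tert-butyl (5-hydroxy-6-methoxy-1-oxo-1,3-dihydroisobenzofuran-4-yl) carbonate | COc1cc2c(c(OC(=O)OC(C)(C)C)c1O)COC2=O
F9 | step 9 | tert-butyl (5-{[(2E,6E)-11-hydroxy-3,7,11-trimethyldodeca-2,6-dien-1-yl]oxy}-6-methoxy-1-oxo-1,3-dihydroisobenzofuran-4-yl) carbonate | COc1cc2c(c(OC(=O)OC(C)(C)C)c1OC/C=C(\C)CC/C=C(\C)CCCC(C)(C)O)COC2=O
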